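**Retrosynthetic overview**
- Ring B is opened last at C7–C8 (alkenyl triflate on C8, primary alkylborane on C7). The 2β-OH comes from a C2 ketone and the side-chain enoate from a methyl ketone.
- C9–C10 (quaternary C10 plus C9) is cut by an Ireland–Claisen rearrangement from an α-oxygen on C2. That oxygen and the C1=C10 alkene come from a C19-carboxyl-directed selenolactonisation of a Diels–Alder cyclohexene; C4 is made quaternary by enolate methylation anti to C6.
- Feature that makes the key step possible: the hepta-1,6-diene C17=C8(OTf)–C9–C10–C5–C6=C7, whose two arms stand cis (both α) on ring A at C10 and C5, so a C7 borane and the C8 triflate meet in a six-membered ring. The ring A alkene C1=C2, next to quaternary C10, takes boron at C2 as a secondary borane that palladium ignores and that becomes the C2 oxygen.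
- Order of rings: ring A (Diels–Alder), a temporary lactone bridge C19–O–C2 (made, then opened), ring B (key step).

Key step: step 16

Convention: carbons carry labdane-type numbers (C18 = methyl on C4, C19 = carboxyl on C4, C20 = methyl on C10, C17 = exocyclic CH2); β is the face of the C10 methyl. The target SMILES puts H-5, C20, H-9, C18 and the 2-OH on the β-face and C19, C6 and C11 on the α-face, so the decalin is cis-fused (labdane numbering 2S,4R,5S,9R,10R), and the route is built for exactly this isomer.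
The enantiomer of the oxazaborolidinium salt of step 1 is chosen to give the Diels–Alder adduct with the C5 configuration drawn.

**Route**

Step 1
Reactants: 1 (E)-penta-1,3-diene; 2 ethyl (E)-4-oxobut-2-enoate
Product: 3 ethyl 6-formyl-5-methylcyclohex-3-ene-1-carboxylate
Conditions: 3,3-diphenyl-1-(2-methylphenyl)tetrahydro-1H,3H-pyrrolo[1,2-c][1,3,2]oxazaborole·HNTf2 (10 mol%, the enantiomer that delivers 3), CH2Cl2, −78 °C
Reagents that add atoms: none
Why: Lewis-acid-catalysed asymmetric Diels–Alder reaction in which the boron-bound formyl group makes C4 the electrophilic terminus (unsubstituted diene terminus to C4, methyl-bearing terminus to C5), the formyl group adds endo (C10 methyl cis to CHO) and the chiral oxazaborolidinium shields one enal face, which sets C5, the only centre of 3 that is carried to the target.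

Step 2
Reactants: 3 ethyl 6-formyl-5-methylcyclohex-3-ene-1-carboxylate
Product: 4 ethyl 6-(1,3-dioxolan-2-yl)-5-methylcyclohex-3-ene-1-carboxylate
Conditions: Me3SiOCH2CH2OSiMe3, Me3SiOTf (cat.), CH2Cl2, −78 → −20 °C
Reagents that add atoms: 1,2-bis(trimethylsilyloxy)ethane, C[Si](C)(C)OCCO[Si](C)(C)C
Why: Aprotic acetalisation at low temperature masks the aldehyde for the carbanion and selenium chemistry ahead without epimerising C5.

Step 3
Reactants: 4 ethyl 6-(1,3-dioxolan-2-yl)-5-methylcyclohex-3-ene-1-carboxylate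
Product: 5 6-(1,3-dioxolan-2-yl)-5-methylcyclohex-3-ene-1-carboxylic acid
Conditions: LiOH, THF/H2O, 0 °C → rt; then 1 M HCl to pH 3
Reagents that add atoms: lithium hydroxide, [Li+].[OH-]
Why: Saponification of the unhindered secondary ester; the configuration at C4 does not matter because C4 becomes an enolate carbon in the next step.

Step 4
Reactants: 5 6-(1,3-dioxolan-2-yl)-5-methylcyclohex-3-ene-1-carboxylic acid
Product: 6 6-(1,3-dioxolan-2-yl)-1,5-dimethylcyclohex-3-ene-1-carboxylic acid
Conditions: LiN(i-Pr)2 (2.2 equiv), THF, −78 → −20 °C; MeI, −78 °C → rt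
Reagents that add atoms: iodomethane, CI
Why: Alkylation of the carboxylic acid dianion, in which the dioxolanyl group on C5 sits axial to avoid allylic strain with the enediolate and iodomethane enters anti to it, so the new methyl on quaternary C4 is β and C19 is cis to C6.

Step 5
Reactants: 6 6-(1,3-dioxolan-2-yl)-1,5-dimethylcyclohex-3-ene-1-carboxylic acid
Product: 9 2-(1,3-dioxolan-2-yl)-1,3-dimethyl-6-oxabicyclo[3.2.1]oct-3-en-7-one, via phenylselenolactone 7 (not isolated), via selenoxide 8 (not isolated)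
Conditions: N-(phenylselanyl)phthalimide, (1S)-10-camphorsulfonic acid (cat.), CH2Cl2, 0 °C; then 30% H2O2, THF, 0 °C → rt
Reagents that add atoms: none
Why: Selenolactonisation then selenoxide syn-elimination: the α-carboxyl opens the seleniranium ion at C2 in an anti addition (O α on C2, Se β on C1, bridged five-membered lactone) and the selenoxide can eliminate only towards the cis hydrogen on C10 because C2 is a bridgehead, which fixes the C2 oxygen cis to C19 and moves the alkene to C1=C10.

Step 6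
Reactants: 9 2-(1,3-dioxolan-2-yl)-1,3-dimethyl-6-oxabicyclo[3.2.1]oct-3-en-7-one
Product: 10 methyl 2-(1,3-dioxolan-2-yl)-5-hydroxy-1,3-dimethylcyclohex-3-ene-1-carboxylate
Conditions: K2CO3 (cat.), MeOH, 0 °C
Reagents that add atoms: methanol, CO
Why: Base-catalysed methanolysis (transesterification) of the strained bridged lactone should give the methyl ester and free the 2α allylic alcohol without touching a stereocentre.

Step 7
Reactants: 10 methyl 2-(1,3-dioxolan-2-yl)-5-hydroxy-1,3-dimethylcyclohex-3-ene-1-carboxylate; 11 hex-5-enoic acid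
Product: 12 methyl 2-(1,3-dioxolan-2-yl)-5-(hex-5-enoyloxy)-1,3-dimethylcyclohex-3-ene-1-carboxylate
Conditions: N,N'-dicyclohexylcarbodiimide, 4-(dimethylamino)pyridine (cat.), CH2Cl2, 0 °C → rt
Reagents that add atoms: none
Why: Steglich esterification of the secondary allylic alcohol under neutral conditions, with retention at C2.

Step 8
Reactants: 12 methyl 2-(1,3-dioxolan-2-yl)-5-(hex-5-enoyloxy)-1,3-dimethylcyclohex-3-ene-1-carboxylate
Product: 15 2-[6-(1,3-dioxolan-2-yl)-5-(methoxycarbonyl)-1,5-dimethylcyclohex-2-en-1-yl]hex-5-enoic acid, via silyl ketene acetal 13 (not isolated), via trimethylsilyl ester 14 (not isolated)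
Conditions: LiN(i-Pr)2, Me3SiCl, THF/DMPU, −78 °C; then 65 °C; 1 M HCl work-up
Reagents that add atoms: none
Why: Ireland–Claisen rearrangement, whose suprafacial [3,3] shift delivers C9 to C10 on the α-face that carried the C2 oxygen (quaternary C10 with methyl β, C9 cis to C6 and C19), while the ketene acetal with C11 cis to the silyloxy group reacts through the boat-like transition state favoured by cyclohexenyl esters (hydrogen, not C11, over the ring), which gives the C9 configuration of the target.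

Step 9
Reactants: 15 2-[6-(1,3-dioxolan-2-yl)-5-(methoxycarbonyl)-1,5-dimethylcyclohex-2-en-1-yl]hex-5-enoic acid
Product: 17 methyl 2-(1,3-dioxolan-2-yl)-3-{1-[methoxy(methyl)amino]-1-oxohex-5-en-2-yl}-1,3-dimethylcyclohex-4-ene-1-carboxylate, via acyl imidazole 16 (not isolated)
Conditions: 1,1'-carbonyldiimidazole, CH2Cl2, rt; then MeNH(OMe)·HCl
Reagents that add atoms: N,O-dimethylhydroxylamine hydrochloride, CNOC.Cl
Why: Amide formation through the acyl imidazole turns the acid into an N-methoxy-N-methylamide that accepts exactly one carbon nucleophile, under conditions too mild to epimerise C9.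

Step 10
Reactants: 17 methyl 2-(1,3-dioxolan-2-yl)-3-{1-[methoxy(methyl)amino]-1-oxohex-5-en-2-yl}-1,3-dimethylcyclohex-4-ene-1-carboxylate
Product: 18 methyl 2-(1,3-dioxolan-2-yl)-1,3-dimethyl-3-(2-oxohept-6-en-3-yl)cyclohex-4-ene-1-carboxylate
Conditions: MeMgBr, THF, −78 → 0 °C; aq NH4Cl
Reagents that add atoms: methylmagnesium bromide, C[Mg]Br
Why: Ketone synthesis from an N-methoxy-N-methylamide, in which the chelated tetrahedral intermediate survives until work-up so that only the methyl ketone forms, while the C19 ester on a quaternary carbon is not attacked at low temperature.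

Step 11
Reactants: 18 methyl 2-(1,3-dioxolan-2-yl)-1,3-dimethyl-3-(2-oxohept-6-en-3-yl)cyclohex-4-ene-1-carboxylate
Product: 19 methyl 2-(1,3-dioxolan-2-yl)-1,3-dimethyl-3-[2-(trifluoromethanesulfonyloxy)hepta-1,6-dien-3-yl]cyclohex-4-ene-1-carboxylate
Conditions: KN(SiMe3)2, THF, −78 °C; PhNTf2
Reagents that add atoms: N-phenylbis(trifluoromethanesulfonimide), O=S(=O)(N(c1ccccc1)S(=O)(=O)C(F)(F)F)C(F)(F)F
Why: Kinetic enolisation at the methyl group (the C9 hydrogen is tertiary and flanked by quaternary C10) followed by O-sulfonylation should give the 1,1-disubstituted alkenyl triflate, which also protects C9 from epimerisation.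

Step 12
Reactants: 19 methyl 2-(1,3-dioxolan-2-yl)-1,3-dimethyl-3-[2-(trifluoromethanesulfonyloxy)hepta-1,6-dien-3-yl]cyclohex-4-ene-1-carboxylate
Product: 20 methyl 2-(1,3-dioxolan-2-yl)-1,3-dimethyl-3-[6-oxo-2-(trifluoromethanesulfonyloxy)hept-1-en-3-yl]cyclohex-4-ene-1-carboxylate
Conditions: PdCl2 (10 mol%), CuCl (1 equiv), O2 (1 atm), DMF/H2O, rt
Reagents that add atoms: water, O
Why: Wacker oxidation, in which the monosubstituted terminal alkene is hydroxypalladated with Markovnikov selectivity much faster than the cis-disubstituted ring alkene or the electron-poor alkenyl triflate, giving the side-chain methyl ketone.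

Step 13
Reactants: 20 methyl 2-(1,3-dioxolan-2-yl)-1,3-dimethyl-3-[6-oxo-2-(trifluoromethanesulfonyloxy)hept-1-en-3-yl]cyclohex-4-ene-1-carboxylate; 21 trimethyl phosphonoacetate
Product: 22 methyl 2-(1,3-dioxolan-2-yl)-3-[(6E)-8-methoxy-6-methyl-8-oxo-2-(trifluoromethanesulfonyloxy)octa-1,6-dien-3-yl]-1,3-dimethylcyclohex-4-ene-1-carboxylate
Conditions: NaH, THF, 0 → 50 °C
Reagents that add atoms: none
Why: Horner–Wadsworth–Emmons olefination of the methyl ketone with a stabilised phosphonate anion should give mainly the (E)-enoate (ester trans to the larger C12 chain), the minor (Z)-isomer being removed by chromatography.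

Step 14
Reactants: 22 methyl 2-(1,3-dioxolan-2-yl)-3-[(6E)-8-methoxy-6-methyl-8-oxo-2-(trifluoromethanesulfonyloxy)octa-1,6-dien-3-yl]-1,3-dimethylcyclohex-4-ene-1-carboxylate
Product: 23 methyl 2-formyl-3-[(6E)-8-methoxy-6-methyl-8-oxo-2-(trifluoromethanesulfonyloxy)octa-1,6-dien-3-yl]-1,3-dimethylcyclohex-4-ene-1-carboxylate
Conditions: 2 M HCl, THF, 40 °C
Reagents that add atoms: water, O
Why: Acid-catalysed acetal hydrolysis frees the C6 aldehyde only now, when C10 is quaternary and the aldehyde can no longer slip into conjugation, and the alkenyl triflate and enoate tolerate dilute aqueous acid.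

Step 15
Reactants: 23 methyl 2-formyl-3-[(6E)-8-methoxy-6-methyl-8-oxo-2-(trifluoromethanesulfonyloxy)octa-1,6-dien-3-yl]-1,3-dimethylcyclohex-4-ene-1-carboxylate
Product: 24 methyl 2-ethenyl-3-[(6E)-8-methoxy-6-methyl-8-oxo-2-(trifluoromethanesulfonyloxy)octa-1,6-dien-3-yl]-1,3-dimethylcyclohex-4-ene-1-carboxylate
Conditions: Ph3PCH3Br, KN(SiMe3)2, THF, −78 → 0 °C
Reagents that add atoms: methyltriphenylphosphonium bromide, C[P+](c1ccccc1)(c1ccccc1)c1ccccc1.[Br-]
Why: Wittig methylenation with the non-stabilised ylide converts the hindered aldehyde into the C6=C7 vinyl group at low temperature, leaving esters, enoate and triflate untouched.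

Step 16
Reactants: 24 methyl 2-ethenyl-3-[(6E)-8-methoxy-6-methyl-8-oxo-2-(trifluoromethanesulfonyloxy)octa-1,6-dien-3-yl]-1,3-dimethylcyclohex-4-ene-1-carboxylate
Product: 27 methyl 3-hydroxy-5-[(3E)-5-methoxy-3-methyl-5-oxopent-3-en-1-yl]-1,4a-dimethyl-6-methylidenedecahydronaphthalene-1-carboxylate (C2 epimers), via bis-alkylborane 25 (not isolated), via bicyclic C2 borane 26 (not isolated)
Conditions: 9-borabicyclo[3.3.1]nonane (9-BBN-H, 2.6 equiv), THF, rt then 65 °C; then PdCl2(dppf) [dppf = 1,1'-bis(diphenylphosphino)ferrocene] (10 mol%), AsPh3, aq Cs2CO3, DMF/THF, 50 °C, 0.005 M; then NaBO3·4H2O, rt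
Reagents that add atoms: sodium perborate tetrahydrate, [Na+].[O-]OB=O.O.O.O.O
Why: 9-BBN adds anti-Markovnikov and syn to the two C=C bonds that are not deactivated, placing boron on terminal C7 and, on heating, on C2 of the ring alkene (C1 is neopentylic next to quaternary C10), while the alkenyl triflate and the β,β-disubstituted enoate are left alone. Zerovalent palladium then inserts into the C8–OTf bond, the base-activated primary C7–boron bond transmetalates and reductive elimination forms C7–C8; the closest known reaction type is the intramolecular B-alkyl Suzuki–Miyaura cyclisation of 2-halo- or 2-triflyloxy-hepta-1,6-dienes to methylenecyclohexanes. Ring B (C5–C6–C7–C8–C9–C10) closes in the exo sense, with C17 left outside as the methylidene carbon, helped by the cis arrangement of the two arms on C5 and C10. The coupling creates no stereocentre: the cis ring fusion follows from C6 and C9 both being α and C9 is not touched, while the C2 carbinol centre formed in the oxidation is not controlled and both epimers converge in step 17. The selectivities needed are primary over secondary alkylborane in the transmetalation (the secondary C2 borane does not transfer and is oxidised to the alcohol afterwards) and ring closure over intermolecular coupling, which high dilution secures.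

Step 17
Reactants: 27 methyl 3-hydroxy-5-[(3E)-5-methoxy-3-methyl-5-oxopent-3-en-1-yl]-1,4a-dimethyl-6-methylidenedecahydronaphthalene-1-carboxylate (C2 epimers)
Product: 28 methyl 5-[(3E)-5-methoxy-3-methyl-5-oxopent-3-en-1-yl]-1,4a-dimethyl-6-methylidene-3-oxodecahydronaphthalene-1-carboxylate
Conditions: Dess–Martin periodinane, NaHCO3, CH2Cl2, 0 °C → rt
Reagents that add atoms: none
Why: Dess–Martin oxidation of the secondary alcohol converges both C2 epimers into one ketone under neutral conditions that do not isomerise the exocyclic alkene.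

Step 18
Reactants: 28 methyl 5-[(3E)-5-methoxy-3-methyl-5-oxopent-3-en-1-yl]-1,4a-dimethyl-6-methylidene-3-oxodecahydronaphthalene-1-carboxylate
Product: 29 methyl (1R,3S,4aR,5R,8aS)-3-hydroxy-5-[(3E)-5-methoxy-3-methyl-5-oxopent-3-en-1-yl]-1,4a-dimethyl-6-methylidenedecahydronaphthalene-1-carboxylate
Conditions: NaBH4, MeOH, −40 → 0 °C
Reagents that add atoms: none
Why: Hydride reduction of a cyclohexanone in which, in the expected conformer of the cis-decalin (C11 equatorial on ring B, C18 and C20 both axial on the β-face of ring A), the two axial methyl groups 1,3 to C2 block the β-face, so hydride enters from the α-face and gives the axial 2β-alcohol, the enoate and esters being inert to NaBH4 at low temperature.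

Step 19
Reactants: 29 methyl (1R,3S,4aR,5R,8aS)-3-hydroxy-5-[(3E)-5-methoxy-3-methyl-5-oxopent-3-en-1-yl]-1,4a-dimethyl-6-methylidenedecahydronaphthalene-1-carboxylate
Product: 30 (1R,3S,4aR,5R,8aS)-5-[(3E)-4-carboxy-3-methylbut-3-en-1-yl]-3-hydroxy-1,4a-dimethyl-6-methylidenedecahydronaphthalene-1-carboxylic acid
Conditions: LiOH (excess), THF/MeOH/H2O, 60 °C; then 1 M HCl
Reagents that add atoms: lithium hydroxide, [Li+].[OH-]
Why: Saponification of both methyl esters (the C19 ester sits on a quaternary carbon and needs warming) and acidification should give the diacid, since no centre is epimerisable under these conditions and the 2β-hydroxyl, trans to C19, cannot lactonise.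

**Compound list**

1 | (E)-penta-1,3-diene | C/C=C/C=C | starting material
2 | ethyl (E)-4-oxobut-2-enoate | CCOC(=O)/C=C/C=O | starting material
3 | ethyl 6-formyl-5-methylcyclohex-3-ene-1-carboxylate (C4 ester β, C5 CHO α, C10 CH3 α; CHO and CH3 cis, ester trans to CHO) | CCOC(=O)[C@H]1CC=C[C@H](C)[C@@H]1C=O | intermediate
4 | ethyl 6-(1,3-dioxolan-2-yl)-5-methylcyclohex-3-ene-1-carboxylate (same configuration as 3) | CCOC(=O)[C@H]1CC=C[C@H](C)[C@@H]1C1OCCO1 | intermediate
5 | 6-(1,3-dioxolan-2-yl)-5-methylcyclohex-3-ene-1-carboxylic acid (same configuration as 3) | OC(=O)[C@H]1CC=C[C@H](C)[C@@H]1C1OCCO1 | intermediate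
6 | 6-(1,3-dioxolan-2-yl)-1,5-dimethylcyclohex-3-ene-1-carboxylic acid (CO2H, dioxolanyl and C10 CH3 all α and cis; C4 CH3 β) | OC(=O)[C@]1(C)CC=C[C@H](C)[C@@H]1C1OCCO1 | intermediate
7 | 2-(1,3-dioxolan-2-yl)-1,3-dimethyl-4-(phenylselanyl)-6-oxabicyclo[3.2.1]octan-7-one (lactone O on C2 α, Se on C1 β) | O=C1O[C@@H]2[C@@H]([Se]c3ccccc3)[C@H](C)[C@H](C3OCCO3)[C@@]1(C)C2 | intermediate (not isolated)
8 | Se-oxide of 7 | O=C1O[C@@H]2[C@@H]([Se](=O)c3ccccc3)[C@H](C)[C@H](C3OCCO3)[C@@]1(C)C2 | intermediate (not isolated)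
9 | 2-(1,3-dioxolan-2-yl)-1,3-dimethyl-6-oxabicyclo[3.2.1]oct-3-en-7-one (lactone bridge C19–O–C2 on the α-face, dioxolanyl α, C4 CH3 β) | O=C1O[C@@H]2C=C(C)[C@H](C3OCCO3)[C@@]1(C)C2 | intermediate
10 | methyl 2-(1,3-dioxolan-2-yl)-5-hydroxy-1,3-dimethylcyclohex-3-ene-1-carboxylate (CO2Me, dioxolanyl and OH all α; C4 CH3 β) | COC(=O)[C@]1(C)C[C@H](O)C=C(C)[C@@H]1C1OCCO1 | intermediate
11 | hex-5-enoic acid | OC(=O)CCCC=C | starting material
12 | methyl 2-(1,3-dioxolan-2-yl)-5-(hex-5-enoyloxy)-1,3-dimethylcyclohex-3-ene-1-carboxylate (configuration as 10) | COC(=O)[C@]1(C)C[C@H](OC(=O)CCCC=C)C=C(C)[C@@H]1C1OCCO1 | intermediate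
13 | trimethylsilyl ketene acetal of 12 (C11 cis to OSiMe3) | COC(=O)[C@]1(C)C[C@H](O/C(O[Si](C)(C)C)=C/CCC=C)C=C(C)[C@@H]1C1OCCO1 | intermediate (not isolated)
14 | trimethylsilyl ester of 15 | COC(=O)[C@]1(C)CC=C[C@](C)([C@H](CCC=C)C(=O)O[Si](C)(C)C)[C@@H]1C1OCCO1 | intermediate (not isolated)
15 | 2-[6-(1,3-dioxolan-2-yl)-5-(methoxycarbonyl)-1,5-dimethylcyclohex-2-en-1-yl]hex-5-enoic acid (C10: CH3 β, C9 α; C9 as in the target; C5 dioxolanyl α; C4 CO2Me α) | COC(=O)[C@]1(C)CC=C[C@](C)([C@H](CCC=C)C(=O)O)[C@@H]1C1OCCO1 | intermediate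
16 | N-acylimidazole of 15 | COC(=O)[C@]1(C)CC=C[C@](C)([C@H](CCC=C)C(=O)n2ccnc2)[C@@H]1C1OCCO1 | intermediate (not isolated)
17 | methyl 2-(1,3-dioxolan-2-yl)-3-{1-[methoxy(methyl)amino]-1-oxohex-5-en-2-yl}-1,3-dimethylcyclohex-4-ene-1-carboxylate (configuration as 15) | COC(=O)[C@]1(C)CC=C[C@](C)([C@H](CCC=C)C(=O)N(C)OC)[C@@H]1C1OCCO1 | intermediate
18 | methyl 2-(1,3-dioxolan-2-yl)-1,3-dimethyl-3-(2-oxohept-6-en-3-yl)cyclohex-4-ene-1-carboxylate (configuration as 15) | COC(=O)[C@]1(C)CC=C[C@](C)([C@H](CCC=C)C(C)=O)[C@@H]1C1OCCO1 | intermediate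
19 | methyl 2-(1,3-dioxolan-2-yl)-1,3-dimethyl-3-[2-(trifluoromethanesulfonyloxy)hepta-1,6-dien-3-yl]cyclohex-4-ene-1-carboxylate (configuration as 15) | COC(=O)[C@]1(C)CC=C[C@](C)([C@H](CCC=C)C(=C)OS(=O)(=O)C(F)(F)F)[C@@H]1C1OCCO1 | intermediate
20 | methyl 2-(1,3-dioxolan-2-yl)-1,3-dimethyl-3-[6-oxo-2-(trifluoromethanesulfonyloxy)hept-1-en-3-yl]cyclohex-4-ene-1-carboxylate (configuration as 15) | COC(=O)[C@]1(C)CC=C[C@](C)([C@H](CCC(C)=O)C(=C)OS(=O)(=O)C(F)(F)F)[C@@H]1C1OCCO1 | intermediate
21 | trimethyl phosphonoacetate | COC(=O)CP(=O)(OC)OC | starting material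
22 | methyl 2-(1,3-dioxolan-2-yl)-3-[(6E)-8-methoxy-6-methyl-8-oxo-2-(trifluoromethanesulfonyloxy)octa-1,6-dien-3-yl]-1,3-dimethylcyclohex-4-ene-1-carboxylate (configuration as 15) | COC(=O)[C@]1(C)CC=C[C@](C)([C@H](CC/C(C)=C/C(=O)OC)C(=C)OS(=O)(=O)C(F)(F)F)[C@@H]1C1OCCO1 | intermediate
23 | methyl 2-formyl-3-[(6E)-8-methoxy-6-methyl-8-oxo-2-(trifluoromethanesulfonyloxy)octa-1,6-dien-3-yl]-1,3-dimethylcyclohex-4-ene-1-carboxylate (CHO α, cis to C9 and CO2Me) | COC(=O)[C@]1(C)CC=C[C@](C)([C@H](CC/C(C)=C/C(=O)OC)C(=C)OS(=O)(=O)C(F)(F)F)[C@@H]1C=O | intermediate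
24 | methyl 2-ethenyl-3-[(6E)-8-methoxy-6-methyl-8-oxo-2-(trifluoromethanesulfonyloxy)octa-1,6-dien-3-yl]-1,3-dimethylcyclohex-4-ene-1-carboxylate (vinyl, C9 and CO2Me all α; both ring CH3 β) | COC(=O)[C@]1(C)CC=C[C@](C)([C@H](CC/C(C)=C/C(=O)OC)C(=C)OS(=O)(=O)C(F)(F)F)[C@@H]1C=C | intermediate
25 | bis(9-borabicyclo[3.3.1]nonan-9-yl) adduct of 24 (boron on C7 and on C2, C2 epimers) | COC(=O)[C@]1(C)CC(B2C3CCCC2CCC3)C[C@](C)([C@H](CC/C(C)=C/C(=O)OC)C(=C)OS(=O)(=O)C(F)(F)F)[C@@H]1CCB1C2CCCC1CCC2 | intermediate (not isolated)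
26 | cis-fused bicyclic diester with 9-BBN on C2 (C2 epimers) | C=C1CC[C@H]2[C@](C)(CC(B3C4CCCC3CCC4)C[C@@]2(C)C(=O)OC)[C@@H]1CC/C(C)=C/C(=O)OC | intermediate (not isolated)
27 | methyl 3-hydroxy-5-[(3E)-5-methoxy-3-methyl-5-oxopent-3-en-1-yl]-1,4a-dimethyl-6-methylidenedecahydronaphthalene-1-carboxylate (1R,4aR,5R,8aS; C2 carbinol as epimer mixture) | C=C1CC[C@H]2[C@](C)(CC(O)C[C@@]2(C)C(=O)OC)[C@@H]1CC/C(C)=C/C(=O)OC | intermediate
28 | methyl (1R,4aR,5R,8aS)-5-[(3E)-5-methoxy-3-methyl-5-oxopent-3-en-1-yl]-1,4a-dimethyl-6-methylidene-3-oxodecahydronaphthalene-1-carboxylate | C=C1CC[C@H]2[C@](C)(CC(=O)C[C@@]2(C)C(=O)OC)[C@@H]1CC/C(C)=C/C(=O)OC | intermediate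
29 | methyl (1R,3S,4aR,5R,8aS)-3-hydroxy-5-[(3E)-5-methoxy-3-methyl-5-oxopent-3-en-1-yl]-1,4a-dimethyl-6-methylidenedecahydronaphthalene-1-carboxylate (2β-OH) | C=C1CC[C@H]2[C@](C)(C[C@H](O)C[C@@]2(C)C(=O)OC)[C@@H]1CC/C(C)=C/C(=O)OC | intermediate
30 | (1R,3S,4aR,5R,8aS)-5-[(3E)-4-carboxy-3-methylbut-3-en-1-yl]-3-hydroxy-1,4a-dimethyl-6-methylidenedecahydronaphthalene-1-carboxylic acid | C=C1CC[C@H]2[C@](C)(C[C@H](O)C[C@@]2(C)C(=O)O)[C@@H]1CC/C(C)=C/C(=O)O | target

**Totals**

Total step count: 19. Longest linear sequence: 19 steps (1 and 2 to 30); 11 and 21 are bought.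

**Steps most likely to fail**

Step 8 (Ireland–Claisen rearrangement). The [3,3] shift may be too slow, because the new quaternary centre forms syn to the dioxolanyl group on C5, and the ketene acetal may then decompose. Leakage through the chair-like transition state would erode the C9 configuration. Fallback: from 10, an acid-catalysed Johnson–Claisen rearrangement with trimethyl orthohex-5-enoate (propionic acid cat., xylene, 140 °C) passes through a neutral ketene acetal with no anionic intermediate. It should give methyl 2-[6-(1,3-dioxolan-2-yl)-5-(methoxycarbonyl)-1,5-dimethylcyclohex-2-en-1-yl]hex-5-enoate F1, with the same suprafacial control at C10 but probably lower selectivity at C9. The less hindered ester of F1 is then converted with MeNH(OMe)·HCl and i-PrMgCl into 17, where C9 epimers are separated and the route is rejoined.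

Step 16 (key step). Hydroboration of the hindered ring alkene may stay incomplete, excess borane may reduce the enoate in a conjugate sense, or protodeboronation and intermolecular coupling may outrun the ring-closing transmetalation. Fallback: from 24, the two hydroborations are run as in step 16 (giving 25) and are followed directly by NaBO3·4H2O without palladium. This should give methyl 5-hydroxy-2-(2-hydroxyethyl)-3-[(6E)-8-methoxy-6-methyl-8-oxo-2-(trifluoromethanesulfonyloxy)octa-1,6-dien-3-yl]-1,3-dimethylcyclohexane-1-carboxylate F2. Appel iodination of the primary alcohol only (I2, PPh3, imidazole, 0 °C) then gives methyl 5-hydroxy-2-(2-iodoethyl)-3-[(6E)-8-methoxy-6-methyl-8-oxo-2-(trifluoromethanesulfonyloxy)octa-1,6-dien-3-yl]-1,3-dimethylcyclohexane-1-carboxylate F3. Ring B is closed at C7–C8 by a nickel-catalysed reductive cross-electrophile coupling of the alkyl iodide with the alkenyl triflate (NiBr2·diglyme, 4,4'-di-tert-butyl-2,2'-bipyridine, Mn powder, DMA, rt), which comes back to the route at 27.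

Step 18 (C2 reduction). If ring A reacts through its other chair, hydride may enter from the β-face and give poor or reversed facial selectivity. Fallback: from 28, the same reduction would then give methyl (1R,3R,4aR,5R,8aS)-3-hydroxy-5-[(3E)-5-methoxy-3-methyl-5-oxopent-3-en-1-yl]-1,4a-dimethyl-6-methylidenedecahydronaphthalene-1-carboxylate F4 (2α-alcohol). In that case the β-face is the open one, so a Mitsunobu inversion (4-nitrobenzoic acid, PPh3, diisopropyl azodicarboxylate, THF) should give methyl (1R,3S,4aR,5R,8aS)-5-[(3E)-5-methoxy-3-methyl-5-oxopent-3-en-1-yl]-1,4a-dimethyl-6-methylidene-3-[(4-nitrobenzoyl)oxy]decahydronaphthalene-1-carboxylate F5. The conditions of step 19 cleave all three esters of F5 and return to the route at 30.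

Further compounds
F1 | step 8 | methyl 2-[6-(1,3-dioxolan-2-yl)-5-(methoxycarbonyl)-1,5-dimethylcyclohex-2-en-1-yl]hex-5-enoate | COC(=O)[C@]1(C)CC=C[C@](C)([C@H](CCC=C)C(=O)OC)[C@@H]1C1OCCO1
F2 | step 16 | methyl 5-hydroxy-2-(2-hydroxyethyl)-3-[(6E)-8-methoxy-6-methyl-8-oxo-2-(trifluoromethanesulfonyloxy)octa-1,6-dien-3-yl]-1,3-dimethylcyclohexane-1-carboxylate | COC(=O)[C@]1(C)CC(O)C[C@](C)([C@H](CC/C(C)=C/C(=O)OC)C(=C)OS(=O)(=O)C(F)(F)F)[C@@H]1CCO
F3 | step 16 | methyl 5-hydroxy-2-(2-iodoethyl)-3-[(6E)-8-methoxy-6-methyl-8-oxo-2-(trifluoromethanesulfonyloxy)octa-1,6-dien-3-yl]-1,3-dimethylcyclohexane-1-carboxylate | COC(=O)[C@]1(C)CC(O)C[C@](C)([C@H](CC/C(C)=C/C(=O)OC)C(=C)OS(=O)(=O)C(F)(F)F)[C@@H]1CCI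
F4 | step 18 | methyl (1R,3R,4aR,5R,8aS)-3-hydroxy-5-[(3E)-5-methoxy-3-methyl-5-oxopent-3-en-1-yl]-1,4a-dimethyl-6-methylidenedecahydronaphthalene-1-carboxylate | C=C1CC[C@H]2[C@](C)(C[C@@H](O)C[C@@]2(C)C(=O)OC)[C@@H]1CC/C(C)=C/C(=O)OC
F5 | step 18 | methyl (1R,3S,4aR,5R,8aS)-5-[(3E)-5-methoxy-3-methyl-5-oxopent-3-en-1-yl]-1,4a-dimethyl-6-methylidene-3-[(4-nitrobenzoyl)oxy]decahydronaphthalene-1-carboxylate | C=C1CC[C@H]2[C@](C)(C[C@H](OC(=O)c3ccc(cc3)[N+](=O)[O-])C[C@@]2(C)C(=O)OC)[C@@H]1CC/C(C)=C/C(=O)OC
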